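The two Z-hexenoyl C–O bonds at O3 and O9 are cut first (by way of the bis-ynoate). C11=C12 is then taken back to an ester carbon on C7, and the cis-8α,9α-dioxygenation of ring B (C5–C10) is read as a former C8=C9 olefin.
That olefin makes ring B a Diels–Alder cyclohexene: the diene is C7=C8–C9=C10, the dienophile is C5=C6 with methyl C14 on C5, and the four-atom tether C1–C4 (carrying O3 and methyl C15) is ring A. The ring cuts are C5–C10 and C6–C7.
The open-chain trienoate is cut at C5=C6 (methylenation), C7=C8 (Wittig), C9=C10 (cross-metathesis), C5–C14 (Grignard) and C3–C4 (aldol).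
Forward, the chain is joined in the order C3–C4, C5–C14, C9=C10, C7=C8, C5=C6, and rings A and B then close together in one thermal step. Ring B is oxygenated next, C11 becomes the isopropenyl group, and the acyl groups come last.
C3/C4 come from an oxazolidinone syn-aldol, C5/C10 are relayed from them through a chair-like trans transition state, and C9 (and provisionally C8) come from osmylation anti to C14. C7 is born 7β and is equilibrated beside a C8 ketone, C8 is reset by equatorial hydride delivery, and both Z-olefins come from syn semihydrogenation.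

Key step: step 8

Remark: eremophilane numbering is used and β is the face that carries methyl C14. The target SMILES then reads (3R,4R,5R,7S,8R,9S,10R), a trans-decalin with O3, O9 and the isopropenyl group α-equatorial, the free 8-OH α-axial, and C14/C15 both β.

Step 1
Reactants: 1 (4S)-4-benzyl-3-propanoyl-1,3-oxazolidin-2-one; 2 pent-4-enal
Product: 4 (4S)-4-benzyl-3-[(2S,3R)-3-hydroxy-2-methylhept-6-enoyl]-1,3-oxazolidin-2-one, via dibutylboron Z-enolate 3 (not isolated)
Conditions: n-Bu2BOTf, Et3N, CH2Cl2, 0 °C; 2, −78 → 0 °C; pH 7 buffer, MeOH, 30% H2O2, 0 °C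
Reagents that add atoms: dibutylboron triflate CCCCB(CCCC)OS(=O)(=O)C(F)(F)F (its boron is held only in 3)
Why: Evans syn-aldol reaction, in which the Z-boron enolate reacts through a closed chair transition state on the enolate face left open by the benzyl group of the auxiliary, so that C4 and C3 are set together as the (2S,3R) syn pair that later sits trans-diequatorial on ring A.

Step 2
Reactants: 4 aldol imide
Product: 5 (2S,3R)-3-hydroxy-N-methoxy-N,2-dimethylhept-6-enamide
Conditions: MeNHOMe·HCl, AlMe3, CH2Cl2, 0 °C → rt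
Reagents that add atoms: N,O-dimethylhydroxylamine hydrochloride CNOC.Cl
Why: Weinreb transamidation with the aluminium amide, helped by the free β-hydroxyl, attacks only the exocyclic imide carbonyl, releases the auxiliary for re-use and touches neither stereocentre.

Step 3
Reactants: 5 hydroxy Weinreb amide
Product: 6 (2S,3R)-N-methoxy-N,2-dimethyl-3-(triisopropylsilyloxy)hept-6-enamide
Conditions: TIPSOTf, 2,6-lutidine, CH2Cl2, 0 °C → rt
Reagents that add atoms: triisopropylsilyl triflate CC(C)[Si](OS(=O)(=O)C(F)(F)F)(C(C)C)C(C)C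
Why: Silylation of a secondary alcohol with a silyl triflate and a hindered base is routine, and the triisopropylsilyl ether is chosen because it has to outlast 200 °C, Grignard reagents and the acidic acetonide cleavage of step 13.

Step 4
Reactants: 6 silylated Weinreb amide
Product: 7 (3S,4R)-3-methyl-4-(triisopropylsilyloxy)oct-7-en-2-one
Conditions: MeMgBr, THF, 0 °C; aq NH4Cl
Reagents that add atoms: methylmagnesium bromide C[Mg]Br
Why: Weinreb ketone synthesis, in which the chelated tetrahedral adduct stops at mono-addition and collapses only on quench, so the new methyl (C14) is installed without exposing the α-centre C4 to base as a ketone.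

Step 5
Reactants: 7 methyl ketone; 8 (E)-but-2-enal
Product: 9 (2E,6R,7S)-7-methyl-8-oxo-6-(triisopropylsilyloxy)non-2-enal
Conditions: 8 (5 equiv), second-generation Hoveyda–Grubbs catalyst RuCl2(H2IMes)(=CH-C6H4-2-O-i-Pr) (3 mol %), CH2Cl2, 40 °C
Reagents that add atoms: none
Why: Olefin cross-metathesis of an unhindered terminal alkene with an excess of an electron-poor enal gives the E-enal (C9=C10) under thermodynamic control, and the ketone and silyl ether are inert to the ruthenium carbene.

Step 6
Reactants: 9 keto enal; 10 ethyl (triphenyl-λ5-phosphanylidene)acetate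
Product: 11 ethyl (2E,4E,8R,9S)-9-methyl-10-oxo-8-(triisopropylsilyloxy)undeca-2,4-dienoate
Conditions: 10, CH2Cl2, rt
Reagents that add atoms: none
Why: Wittig olefination with a stabilised ylide is E-selective (C7=C8), takes the aldehyde and not the methyl ketone, and is neutral enough neither to epimerise C4 nor to expel the β-silyloxy group.

Step 7
Reactants: 11 keto dienoate
Product: 12 ethyl (2E,4E,8R,9R)-9,10-dimethyl-8-(triisopropylsilyloxy)undeca-2,4,10-trienoate
Conditions: Cp2Ti(μ-CH2)(μ-Cl)AlMe2 (1.1 equiv), pyridine (cat.), THF/PhMe, −40 → 0 °C; aq NaOH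
Reagents that add atoms: Cp2Ti(μ-CH2)(μ-Cl)AlMe2 (Tebbe reagent), written as Cp2Ti=CH2·ClAlMe2, C=[Ti](C1C=CC=C1)C1C=CC=C1.C[Al](C)Cl
Why: Tebbe methylenation uses a non-basic titanium methylidene, so C4 is not epimerised, and with about one equivalent at low temperature a ketone is taken well before a conjugated ester.

Step 8
Reactants: 12 trienoate
Product: 13 ethyl 3α-(triisopropylsilyloxy)-12,13-dinoreremophil-8-en-11-oate, the trans-fused Δ8-octalin with 4β-Me, 5β-Me (C14), 10α-H and the C7 ester β (cis to C14)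
Conditions: PhMe (0.01 M, degassed), BHT (10 mol %), sealed tube, 200 °C
Reagents that add atoms: none
Why: A concerted, suprafacial thermal [4+2] cycloaddition joins the C7=C8–C9=C10 dienoate to the C5=C6 methylidene, forming C5–C10 and C6–C7 and leaving the new olefin at C8=C9. The closest known reaction type is the thermal intramolecular Diels–Alder reaction of deca-1,7,9-trienes that carry an ester on the diene terminus and an unactivated 1,1-disubstituted dienophile, an established entry to octalins with an angular methyl group; the four-atom tether fixes the fused regiochemistry, and heat alone is used because a Lewis acid would polarise the dienoate against this bond pairing. Ring A closes as the tether ring, its six atoms C10–C1–C2–C3–C4–C5 lying in a chair that is shut by the C5–C10 bond, and ring B closes as the new cyclohexene through both new bonds. C5 and C10 are set by the transition state with C14 endo and the tether exo, which gives the trans fusion, and their absolute sense by the only chair that holds C3–OTIPS and C4–Me equatorial, so that C14 ends cis to C15. C7 is set by the E geometry of both diene double bonds, which obliges the ester to end cis to C1 on ring B and hence cis to C14 (7β), the epimer that step 15 corrects. The step needs one π-face pairing and trans rather than cis fusion: the first is secured by the resident C3/C4 pair, the second only by the lower strain of the chair-like exo-tether array, so a cis-fused minor isomer is expected and is to be removed by chromatography, while high dilution, BHT and exclusion of air hold back intermolecular addition and polymerisation.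

Step 9
Reactants: 13 octalin ester
Product: 14 ethyl 8α,9α-dihydroxy-3α-(triisopropylsilyloxy)-12,13-dinoreremophilan-11-oate (7β-ester)
Conditions: OsO4 (3 mol %), NMO, acetone/H2O, rt; aq Na2SO3
Reagents that add atoms: N-methylmorpholine N-oxide C[N+]1([O-])CCOCC1; water O; OsO4 O=[Os](=O)(=O)=O (catalytic oxygen carrier)
Why: Upjohn dihydroxylation adds both oxygens syn on the α face, anti to the axial C14 methyl and to the pseudo-axial C7 ester, which sets C9 for good and C8 provisionally as the 8α,9α-diol.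

Step 10
Reactants: 14 diol ester
Product: 15 ethyl 8α,9α-(isopropylidenedioxy)-3α-(triisopropylsilyloxy)-12,13-dinoreremophilan-11-oate (7β-ester)
Conditions: Me2C(OMe)2, PPTS (cat.), CH2Cl2, rt
Reagents that add atoms: 2,2-dimethoxypropane COC(C)(C)OC
Why: Acid-catalysed transketalisation of a cis-1,2-diol gives the dioxolane, which masks both hydroxyls as poor leaving groups during the carbonyl chemistry at C11.

Step 11
Reactants: 15 acetonide ester
Product: 17 7β-acetyl acetonide [8α,9α-(isopropylidenedioxy)-3α-(triisopropylsilyloxy)-13-noreremophilan-11-one], via Weinreb amide 16 (not isolated)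
Conditions: MeNHOMe·HCl, i-PrMgCl, THF, −20 → 0 °C; then MeMgBr, 0 °C → rt; aq NH4Cl
Reagents that add atoms: methylmagnesium bromide C[Mg]Br; N,O-dimethylhydroxylamine hydrochloride CNOC.Cl (its atoms are held only in 16)
Why: Magnesium-amide aminolysis of the ester followed in the same flask by Weinreb ketone synthesis stops at the methyl ketone, and any erosion at C7 is harmless because that centre is equilibrated in step 15.

Step 12
Reactants: 17 7β-acetyl acetonide
Product: 18 7β-isopropenyl acetonide, 8α,9α-(isopropylidenedioxy)-3α-(triisopropylsilyloxy)-7-epi-eremophil-11-ene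
Conditions: Cp2Ti(μ-CH2)(μ-Cl)AlMe2, pyridine (cat.), THF/PhMe, −40 °C → rt; aq NaOH
Reagents that add atoms: Cp2Ti(μ-CH2)(μ-Cl)AlMe2 (Tebbe reagent), written as Cp2Ti=CH2·ClAlMe2, C=[Ti](C1C=CC=C1)C1C=CC=C1.C[Al](C)Cl
Why: Tebbe methylenation is small and non-basic enough for a hindered axial acetyl group and avoids the enolate from which the C8 oxygen could be expelled.

Step 13
Reactants: 18 7β-isopropenyl acetonide
Product: 19 7β-isopropenyl-3α-(triisopropylsilyloxy)eremophil-11-ene-8α,9α-diol
Conditions: AcOH/THF/H2O (3:1:1), 45 °C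
Reagents that add atoms: none
Why: Mild aqueous acid hydrolyses the cis-fused dioxolane, while the far more acid-stable triisopropylsilyl ether and the 1,1-disubstituted olefin persist.

Step 14
Reactants: 19 diol
Product: 20 7β-isopropenyl-9α-(tert-butyldimethylsilyloxy)-3α-(triisopropylsilyloxy)eremophil-11-en-8α-ol
Conditions: TBSCl (1.1 equiv), imidazole, DMF, 0 °C
Reagents that add atoms: tert-butyldimethylsilyl chloride CC(C)(C)[Si](C)(C)Cl
Why: Regioselective monosilylation of a cis-diol, in which the equatorial C9 hydroxyl reacts well before the axial C8 hydroxyl that is shielded by the axial hydrogens on C6 and C10, the order known from locked cyclohexanediols and pyranosides.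

Step 15
Reactants: 20 8α-alcohol
Product: 22 7α-isopropenyl-9α-(tert-butyldimethylsilyloxy)-3α-(triisopropylsilyloxy)eremophil-11-en-8-one, via 7β-isopropenyl ketone 21 (not isolated)
Conditions: Dess–Martin periodinane, CH2Cl2, 0 °C → rt; aqueous wash; crude 21, DBU (0.3 equiv), PhMe, rt
Reagents that add atoms: none
Why: Dess–Martin oxidation gives the C8 ketone and base-mediated enolisation then lets C7 relax from the axial site, where isopropenyl and C14 are 1,3-diaxial, to the equatorial 7α site, α-protonation of the dienolate being faster than the γ-protonation that would conjugate the olefin, while C9 holds because its silyloxy group is already equatorial and would meet C14 if axial.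

Step 16
Reactants: 22 7α-isopropenyl ketone
Product: 23 7α-isopropenyl-9α-(tert-butyldimethylsilyloxy)-3α-(triisopropylsilyloxy)eremophil-11-en-8α-ol
Conditions: LiBH(s-Bu)3, THF, −78 °C; then aq NaOH, H2O2, 0 °C
Reagents that add atoms: none
Why: Bulky trialkylborohydride reduction of a cyclohexanone delivers hydride along the equatorial trajectory from the β face, as with 2-isopropenyl- and cis-2,6-disubstituted cyclohexanones, which sets C8 as the axial 8α-alcohol cis to both neighbours.

Step 17
Reactants: 23 bis-silyl ether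
Product: 24 eremophil-11-ene-3α,8α,9α-triol (7α-isopropenyl)
Conditions: n-Bu4NF, THF, rt → 45 °C
Reagents that add atoms: none
Why: Fluoride-induced desilylation removes both silyl ethers, and nothing else in the molecule is sensitive to it.

Step 18
Reactants: 24 triol; 25 hex-2-ynoic acid
Product: 26 8α-hydroxyeremophil-11-ene-3α,9α-diyl bis(hex-2-ynoate)
Conditions: 25 (2.2 equiv), DCC, DMAP (cat.), CH2Cl2, −20 → 0 °C
Reagents that add atoms: none
Why: Steglich esterification under kinetic control acylates the two equatorial hydroxyls at C3 and C9 while the axial C8 hydroxyl, flanked by the equatorial isopropenyl group and the new C9 ester, lags behind as axial hydroxyls do in partial acylations of cyclitols and pyranosides, and the ynoic acid is used because a Z-enoic acid would isomerise under DMAP.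

Step 19
Reactants: 26 bis-ynoate
Product: 27 (3R,4R,5R,7S,8R,9S,10R)-8-hydroxyeremophil-11-ene-3,9-diyl bis[(2Z)-hex-2-enoate], CNP0420276.1
Conditions: H2 (1 atm), Pd/CaCO3 poisoned with Pb(OAc)2, quinoline, EtOAc, rt, stopped after two equivalents of H2
Reagents that add atoms: none
Why: Lindlar-type semihydrogenation delivers one H2 syn to each alkyne and so gives both Z-enoates, and the poisoned catalyst leaves the 1,1-disubstituted C11=C12 olefin alone.

Compound list
1 | (4S)-4-benzyl-3-propanoyl-1,3-oxazolidin-2-one | CCC(=O)N1[C@@H](Cc2ccccc2)COC1=O | starting material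
2 | pent-4-enal | C=CCCC=O | starting material
3 | dibutylboron Z-enolate of 1 | C/C=C(\OB(CCCC)CCCC)N1[C@@H](Cc2ccccc2)COC1=O | intermediate
4 | (4S)-4-benzyl-3-[(2S,3R)-3-hydroxy-2-methylhept-6-enoyl]-1,3-oxazolidin-2-one | O=C([C@@H](C)[C@H](O)CCC=C)N1[C@@H](Cc2ccccc2)COC1=O | intermediate
5 | (2S,3R)-3-hydroxy-N-methoxy-N,2-dimethylhept-6-enamide | CON(C)C(=O)[C@@H](C)[C@H](O)CCC=C | intermediate
6 | (2S,3R)-N-methoxy-N,2-dimethyl-3-(triisopropylsilyloxy)hept-6-enamide | CON(C)C(=O)[C@@H](C)[C@H](O[Si](C(C)C)(C(C)C)C(C)C)CCC=C | intermediate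
7 | (3S,4R)-3-methyl-4-(triisopropylsilyloxy)oct-7-en-2-one | CC(=O)[C@@H](C)[C@H](O[Si](C(C)C)(C(C)C)C(C)C)CCC=C | intermediate
8 | (E)-but-2-enal | C/C=C/C=O | starting material
9 | (2E,6R,7S)-7-methyl-8-oxo-6-(triisopropylsilyloxy)non-2-enal | CC(=O)[C@@H](C)[C@H](O[Si](C(C)C)(C(C)C)C(C)C)CC/C=C/C=O | intermediate
10 | ethyl (triphenyl-λ5-phosphanylidene)acetate | CCOC(=O)C=P(c1ccccc1)(c1ccccc1)c1ccccc1 | starting material
11 | ethyl (2E,4E,8R,9S)-9-methyl-10-oxo-8-(triisopropylsilyloxy)undeca-2,4-dienoate | CC(=O)[C@@H](C)[C@H](O[Si](C(C)C)(C(C)C)C(C)C)CC/C=C/C=C/C(=O)OCC | intermediate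
12 | ethyl (2E,4E,8R,9R)-9,10-dimethyl-8-(triisopropylsilyloxy)undeca-2,4,10-trienoate | C=C(C)[C@@H](C)[C@H](O[Si](C(C)C)(C(C)C)C(C)C)CC/C=C/C=C/C(=O)OCC | intermediate
13 | trans-fused Δ8-octalin ethyl ester, 3α-OTIPS, 4β,5β-dimethyl, 10α-H, 7β-CO2Et | CCOC(=O)[C@H]1C[C@]2(C)[C@@H](C)[C@H](O[Si](C(C)C)(C(C)C)C(C)C)CC[C@H]2C=C1 | intermediate
14 | 8α,9α-diol of 13 (7β-ester) | CCOC(=O)[C@H]1C[C@]2(C)[C@@H](C)[C@H](O[Si](C(C)C)(C(C)C)C(C)C)CC[C@H]2[C@H](O)[C@@H]1O | intermediate
15 | 8α,9α-acetonide of 14 (7β-ester) | CCOC(=O)[C@H]1C[C@]2(C)[C@@H](C)[C@H](O[Si](C(C)C)(C(C)C)C(C)C)CC[C@H]2[C@H](OC3(C)C)[C@@H]1O3 | intermediate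
16 | 7β-(N-methoxy-N-methylcarbamoyl) acetonide | CON(C)C(=O)[C@H]1C[C@]2(C)[C@@H](C)[C@H](O[Si](C(C)C)(C(C)C)C(C)C)CC[C@H]2[C@H](OC3(C)C)[C@@H]1O3 | intermediate
17 | 7β-acetyl acetonide | CC(=O)[C@H]1C[C@]2(C)[C@@H](C)[C@H](O[Si](C(C)C)(C(C)C)C(C)C)CC[C@H]2[C@H](OC3(C)C)[C@@H]1O3 | intermediate
18 | 7β-isopropenyl acetonide | C=C(C)[C@H]1C[C@]2(C)[C@@H](C)[C@H](O[Si](C(C)C)(C(C)C)C(C)C)CC[C@H]2[C@H](OC3(C)C)[C@@H]1O3 | intermediate
19 | 7β-isopropenyl-3α-OTIPS-8α,9α-diol | C=C(C)[C@H]1C[C@]2(C)[C@@H](C)[C@H](O[Si](C(C)C)(C(C)C)C(C)C)CC[C@H]2[C@H](O)[C@@H]1O | intermediate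
20 | 7β-isopropenyl-9α-OTBS-3α-OTIPS-8α-ol | C=C(C)[C@H]1C[C@]2(C)[C@@H](C)[C@H](O[Si](C(C)C)(C(C)C)C(C)C)CC[C@H]2[C@H](O[Si](C)(C)C(C)(C)C)[C@@H]1O | intermediate
21 | 7β-isopropenyl-9α-OTBS-3α-OTIPS-8-one | C=C(C)[C@H]1C[C@]2(C)[C@@H](C)[C@H](O[Si](C(C)C)(C(C)C)C(C)C)CC[C@H]2[C@H](O[Si](C)(C)C(C)(C)C)C1=O | intermediate
22 | 7α-isopropenyl-9α-OTBS-3α-OTIPS-8-one | C=C(C)[C@@H]1C[C@]2(C)[C@@H](C)[C@H](O[Si](C(C)C)(C(C)C)C(C)C)CC[C@H]2[C@H](O[Si](C)(C)C(C)(C)C)C1=O | intermediate
23 | 7α-isopropenyl-9α-OTBS-3α-OTIPS-8α-ol | C=C(C)[C@@H]1C[C@]2(C)[C@@H](C)[C@H](O[Si](C(C)C)(C(C)C)C(C)C)CC[C@H]2[C@H](O[Si](C)(C)C(C)(C)C)[C@@H]1O | intermediate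
24 | eremophil-11-ene-3α,8α,9α-triol (7α-isopropenyl) | C=C(C)[C@@H]1C[C@]2(C)[C@@H](C)[C@H](O)CC[C@H]2[C@H](O)[C@@H]1O | intermediate
25 | hex-2-ynoic acid | CCCC#CC(=O)O | starting material
26 | 8α-hydroxyeremophil-11-ene-3α,9α-diyl bis(hex-2-ynoate) | C=C(C)[C@@H]1C[C@]2(C)[C@@H](C)[C@H](OC(=O)C#CCCC)CC[C@H]2[C@H](OC(=O)C#CCCC)[C@@H]1O | intermediate
27 | (3R,4R,5R,7S,8R,9S,10R)-8-hydroxyeremophil-11-ene-3,9-diyl bis[(2Z)-hex-2-enoate] | C=C(C)[C@@H]1C[C@]2(C)[C@@H](C)[C@H](OC(=O)/C=C\CCC)CC[C@H]2[C@H](OC(=O)/C=C\CCC)[C@@H]1O | target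

Total steps: 19. Longest linear sequence: 19 steps (from 1 or 2 to 27); 8, 10 and 25 enter as purchased.

Steps most likely to fail

Step 8. The preference for the trans-fused over the cis-fused transition state may be too small. The cycloaddition of an unactivated dienophile may also be slow enough for polymerisation to compete.
- The fallback places a removable steric directing group on C9. It sets out from 9 and comes back at 13.
- Bromine is added to the enal (Br2, CH2Cl2, −78 °C) to give the 2,3-dibromoaldehyde F1, which loses HBr in the same flask (Et3N) to give the (Z)-2-bromoenal F2.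
- Wittig olefination with 10 gives the (2E,4Z)-4-bromodienoate ketone F3, and methylenation with Cp2Ti(μ-CH2)(μ-Cl)AlMe2 gives the bromotrienoate F4.
- In F4 the bromine on C9 lies cis to C1 across C9=C10. It raises the s-cis population of the diene and meets the C1–C2 bond only in the cis-fused array (allylic strain). This directing effect is known for decatriene cycloadditions.
- Thermolysis (PhMe, BHT, sealed tube) should therefore favour the trans-fused 9-bromo-octalin F5. Hydrodebromination (Bu3SnH, Pd(PPh3)4 cat., THF) then gives 13.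

Step 15. The C11=C12 double bond may migrate into conjugation with the C8 ketone in competition with epimerisation. The epimerisation itself may be sluggish because the equatorial C7–H is poorly aligned with the carbonyl group.
- The fallback corrects C7 one stage earlier, at the acetyl group. C8 is then never oxidised and keeps the configuration given by osmylation. It sets out from 17 and comes back at 24.
- Brief equilibration (K2CO3, MeOH, rt) moves the acetyl group out of its 1,3-diaxial contact with C14 and gives the 7α-acetyl acetonide F6. The exposure is kept short so that the C8 oxygen is not eliminated.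
- Methylenation with Cp2Ti(μ-CH2)(μ-Cl)AlMe2 gives the 7α-isopropenyl acetonide F7.
- Aqueous acetic acid gives the 7α-isopropenyl 8α,9α-diol F8, and n-Bu4NF gives 24.

Step 18. Discrimination between the equatorial and the axial hydroxyls may be insufficient, which would lead to acylation at O8 or to acyl migration from O9 to O8.
- The fallback blocks O8 instead of relying on relative rates. It sets out from 23 and comes back at 26.
- The free axial hydroxyl is etherified (4-methoxybenzyl trichloroacetimidate, La(OTf)3 cat., PhMe) to give the 8-O-PMB ether F9.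
- n-Bu4NF gives the 3α,9α-diol F10, in which only the two wanted hydroxyls are free.
- Exhaustive Steglich acylation with 25 gives the 8-O-PMB bis-ynoate F11.
- DDQ (CH2Cl2, pH 7 buffer, 0 °C) removes the benzyl group and gives 26.

Further compounds
F1 | step 8 | (6R,7S)-2,3-dibromo-7-methyl-8-oxo-6-(triisopropylsilyloxy)nonanal (anti adducts, both diastereomers, not isolated) | CC(=O)[C@@H](C)[C@H](O[Si](C(C)C)(C(C)C)C(C)C)CCC(Br)C(Br)C=O
F2 | step 8 | (2Z,6R,7S)-2-bromo-7-methyl-8-oxo-6-(triisopropylsilyloxy)non-2-enal | CC(=O)[C@@H](C)[C@H](O[Si](C(C)C)(C(C)C)C(C)C)CC/C=C(\Br)C=O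
F3 | step 8 | ethyl (2E,4Z,8R,9S)-4-bromo-9-methyl-10-oxo-8-(triisopropylsilyloxy)undeca-2,4-dienoate | CC(=O)[C@@H](C)[C@H](O[Si](C(C)C)(C(C)C)C(C)C)CC/C=C(\Br)/C=C/C(=O)OCC
F4 | step 8 | ethyl (2E,4Z,8R,9R)-4-bromo-9,10-dimethyl-8-(triisopropylsilyloxy)undeca-2,4,10-trienoate | C=C(C)[C@@H](C)[C@H](O[Si](C(C)C)(C(C)C)C(C)C)CC/C=C(\Br)/C=C/C(=O)OCC
F5 | step 8 | 9-bromo analogue of 13 (trans-fused, 7β-ester) | CCOC(=O)[C@H]1C[C@]2(C)[C@@H](C)[C@H](O[Si](C(C)C)(C(C)C)C(C)C)CC[C@H]2C(Br)=C1
F6 | step 15 | 7α-acetyl acetonide (C7 epimer of 17) | CC(=O)[C@@H]1C[C@]2(C)[C@@H](C)[C@H](O[Si](C(C)C)(C(C)C)C(C)C)CC[C@H]2[C@H](OC3(C)C)[C@@H]1O3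
F7 | step 15 | 7α-isopropenyl acetonide (C7 epimer of 18) | C=C(C)[C@@H]1C[C@]2(C)[C@@H](C)[C@H](O[Si](C(C)C)(C(C)C)C(C)C)CC[C@H]2[C@H](OC3(C)C)[C@@H]1O3
F8 | step 15 | 7α-isopropenyl-3α-OTIPS-8α,9α-diol (C7 epimer of 19) | C=C(C)[C@@H]1C[C@]2(C)[C@@H](C)[C@H](O[Si](C(C)C)(C(C)C)C(C)C)CC[C@H]2[C@H](O)[C@@H]1O
F9 | step 18 | 8-O-(4-methoxybenzyl) ether of 23 | C=C(C)[C@@H]1C[C@]2(C)[C@@H](C)[C@H](O[Si](C(C)C)(C(C)C)C(C)C)CC[C@H]2[C@H](O[Si](C)(C)C(C)(C)C)[C@@H]1OCc3ccc(OC)cc3
F10 | step 18 | 8α-(4-methoxybenzyloxy)eremophil-11-ene-3α,9α-diol | C=C(C)[C@@H]1C[C@]2(C)[C@@H](C)[C@H](O)CC[C@H]2[C@H](O)[C@@H]1OCc3ccc(OC)cc3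
F11 | step 18 | 8α-(4-methoxybenzyloxy)eremophil-11-ene-3α,9α-diyl bis(hex-2-ynoate) | C=C(C)[C@@H]1C[C@]2(C)[C@@H](C)[C@H](OC(=O)C#CCCC)CC[C@H]2[C@H](OC(=O)C#CCCC)[C@@H]1OCc3ccc(OC)cc3
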